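## Retrosynthetic overview

1. C2=C3 is made last by E1cB loss of pivalic acid. Just before that, acylation of C8-OH with N-methylurocanic acid traps the 4,7-furanose (dihydrofuran) form of a 4,8-pyranose hemiketal.
2. The pyranose comes from Achmatowicz oxidation of a C8 furfuryl alcohol held in a [6](2,5)furanophane, then methyl addition to the C7 ketone anti to the carbon bridge.
3. The ten-membered ring is closed at C7–C8 by an intramolecular Nozaki–Hiyama–Kishi reaction (2-bromofuran onto the C8 aldehyde). C8 is then fixed by oxidation and CBS reduction.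
4. C2–C3 comes from an aldol between methyl (5-bromofuran-2-yl)acetate (carries C3–C7 and the C15 ester) and the C1 aldehyde. It is kept sp3 (C2-OPiv) until the furan is gone, to avoid a strained alkenyl furanophane.
5. C1, C10 and C14 come from (R)-α-phellandrene by dichloroketene [2+2] and Bredereck/retro-Claisen opening. Ring order: cyclohexene (chiral pool) → ten-membered furanophane → pyranose → dihydrofuran.

Assumptions and conventions:
- Atom labels C1–C15 follow sarcodictyin numbering. Numbered compounds are starting materials, intermediates and the target; stock reagents are given by name and SMILES in each step.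
- Compounds 11–17 and 21 are carried as mixtures at C2/C3, since both centres are erased in Step 16; these two centres are left undefined in the SMILES.
- The route is a proposal: the early steps and the furanophane/Achmatowicz logic follow known chemistry, but the sequence as a whole has not been run.

## Route

**Step 1**
Reactants: 1 (R)-(−)-α-phellandrene; 2 trichloroacetyl chloride
Product: 3, cis-fused 8,8-dichloro-2-methyl-5-(propan-2-yl)bicyclo[4.2.0]oct-2-en-7-one, cyclobutanone anti to the isopropyl group, C=O on the carbon next to the iPr-bearing carbon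
Conditions: activated Zn, Et2O, ultrasound, 0 °C → rt
Reagents that add atoms: 2 trichloroacetyl chloride, ClC(Cl)(Cl)C(Cl)=O (delivers Cl2C=C=O)
Why: Ketene–alkene [2+2] cycloaddition at the less substituted diene double bond, carbonyl carbon to the diene terminus and on the face anti to iPr, sets C1 and C10 (cis) relative to C14.

**Step 2**
Reactants: 3
Product: 4, cis-fused 2-methyl-5-(propan-2-yl)bicyclo[4.2.0]oct-2-en-7-one
Conditions: Zn dust, NH4Cl, MeOH, rt
Reagents that add atoms: none
Why: Reductive dehalogenation of the α,α-dichloroketone by zinc leaves the alkene and all stereocentres untouched.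

**Step 3**
Reactants: 4; 5 Bredereck's reagent (tert-butoxybis(dimethylamino)methane)
Product: 6, the 8-[(dimethylamino)methylidene] derivative of 4 (E assumed; geometry is irrelevant)
Conditions: neat 5, 60 °C
Reagents that add atoms: 5, CN(C)C(OC(C)(C)C)N(C)C (adds =CH–NMe2)
Why: Bredereck aminomethylenation occurs at the only α-CH2 of the cyclobutanone.

**Step 4**
Reactants: 6
Product: 7, methyl (1R,2R,6R)-2-(2,2-dimethoxyethyl)-3-methyl-6-(propan-2-yl)cyclohex-3-ene-1-carboxylate (ester and acetal chain cis, ester trans to iPr)
Conditions: TsOH·H2O, MeOH, 60 °C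
Reagents that add atoms: methanol, CO (three OMe groups)
Why: Acid-catalysed methanolysis and retro-Claisen fragmentation of the strained vinylogous amide gives the C1 ester (C2) and the C8 acetal without touching C1 or C10.

**Step 5**
Reactants: 7
Product: 8, (1R,2R,6R)-2-(2,2-dimethoxyethyl)-3-methyl-6-(propan-2-yl)cyclohex-3-ene-1-carbaldehyde
Conditions: DIBAL-H (1.1 equiv), CH2Cl2, −78 °C; Rochelle salt work-up
Reagents that add atoms: none
Why: Partial reduction of an α-branched methyl ester stops at the aldehyde at −78 °C, and the cold neutral work-up avoids C1 epimerisation.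

**Step 6**
Reactants: 9 methyl 2-(furan-2-yl)acetate
Product: 10, methyl 2-(5-bromofuran-2-yl)acetate
Conditions: NBS, DMF, 0 °C, dark
Reagents that add atoms: N-bromosuccinimide, O=C1CCC(=O)N1Br (adds Br)
Why: Electrophilic aromatic bromination of a 2-alkylfuran is selective for the free α-position (C5).

**Step 7**
Reactants: 8; 10
Product: 11, methyl 2-(5-bromofuran-2-yl)-3-[(1R,2R,6R)-2-(2,2-dimethoxyethyl)-3-methyl-6-(propan-2-yl)cyclohex-3-en-1-yl]-3-(pivaloyloxy)propanoate (C2/C3 mixture)
Conditions: LiHMDS, THF, −78 °C (enolate of 10); add 8; then PivCl, −78 → −20 °C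
Reagents that add atoms: pivaloyl chloride, CC(C)(C)C(Cl)=O (adds pivaloyl)
Why: Lithium ester-enolate aldol addition to the C1 aldehyde forms C2–C3, and in situ O-pivaloylation stops retro-aldol and stores C2=C3 as a β-acyloxy ester; the new centres need no control.

**Step 8**
Reactants: 11
Product: 12, the corresponding aldehyde (2-oxoethyl in place of 2,2-dimethoxyethyl; C2/C3 mixture)
Conditions: PPTS, acetone/H2O (10:1), 40 °C
Reagents that add atoms: water, O (carbonyl oxygen)
Why: Mild acetal hydrolysis frees the C8 aldehyde while the bromofuran, pivalate and methyl ester survive.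

**Step 9**
Reactants: 12
Product: 13, [6](2,5)furanophane with the new C7–C8 bond: C8 secondary alcohol, C3-CO2Me, C2-OPiv, cis-fused cyclohexene (mixture at C8 and C2/C3)
Conditions: CrCl2 (10 equiv), NiCl2 (cat.), DMF, rt, 5 mM, slow addition
Reagents that add atoms: none
Why: Intramolecular Nozaki–Hiyama–Kishi addition of the furyl–Cr species to the aldehyde tolerates the ester, pivalate and acidic C3-H, and closes a ten-membered ring on an sp3 tether like the one known to cyclise in this ring system.

**Step 10**
Reactants: 13
Product: 14, the C8 ketone (2-furyl ketone) of the furanophane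
Conditions: Dess–Martin periodinane, NaHCO3, CH2Cl2, 0 °C → rt
Reagents that add atoms: none
Why: Dess–Martin oxidation of the furfuryl alcohol converges the C8 epimers without base that could trigger pivalate elimination.

**Step 11**
Reactants: 14
Product: 15, (8S)-furfuryl alcohol of the furanophane
Conditions: (R)-Me-CBS (0.5 equiv), catecholborane, toluene, −78 → −40 °C
Reagents that add atoms: none
Why: Corey–Bakshi–Shibata reduction with the furyl group as the large substituent delivers hydride to the Re face to give 8S, and catecholborane leaves the trisubstituted alkene alone.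

**Step 12**
Reactants: 15
Product: 16, bridged 6-hydroxy-2H-pyran-3(6H)-one: ring O links C8 and C4, C7 ketone, C5=C6, C4 hemiketal OH, carbon bridge (C9 and C3) cis on one face
Conditions: DMDO, acetone/CH2Cl2, −78 → 0 °C
Reagents that add atoms: dimethyldioxirane, CC1(C)OO1 (adds O)
Why: Achmatowicz oxidative ring expansion of the electron-rich 2,5-dialkylfuran is faster than epoxidation of the trisubstituted alkene, and the C4 configuration is fixed by the bridge.

**Step 13**
Reactants: 16
Product: 17, (7S,8S)-pyranose diol: C7 tertiary alcohol bearing the new methyl group anti to the carbon bridge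
Conditions: MeLi, CeCl3, THF, −78 °C
Reagents that add atoms: methyllithium, [Li]C (adds CH3)
Why: Organocerium 1,2-addition is selective for the enone ketone over the ester and pivalate and occurs on the convex face opposite the C9–C3 bridge, which sets C7.

**Step 14**
Reactants: 18 1-methyl-1H-imidazole-4-carbaldehyde; 19 malonic acid
Product: 20, (E)-3-(1-methyl-1H-imidazol-4-yl)prop-2-enoic acid (N-methylurocanic acid)
Conditions: pyridine, piperidine (cat.), 100 °C
Reagents that add atoms: 19 malonic acid, OC(=O)CC(=O)O (adds =CH–CO2H after loss of CO2)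
Why: Knoevenagel–Doebner condensation with decarboxylation gives the E-acrylic acid.

**Step 15**
Reactants: 17; 20
Product: 21, 4,7-furanose (2,5-dihydrofuran hemiketal) with the C8 N-methylurocanate, C2-OPiv and C3-H (2,3-dihydro-2-pivaloyloxy-sarcodictyin A)
Conditions: 20, PivCl, Et3N, CH2Cl2, 0 °C (mixed anhydride); then 17, DMAP, ClCH2CH2Cl, rt → 40 °C
Reagents that add atoms: 20, Cn1cnc(/C=C/C(=O)O)c1 (adds the urocanoyl group)
Why: Base-mediated pyranose–furanose hemiketal equilibration exposes the only secondary alcohol (C8) in the furanose form, and its selective acylation drains the equilibrium; C4 is fixed by the cis bridge.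

**Step 16**
Reactants: 21
Product: 22, sarcodictyin A
Conditions: DBU, CH2Cl2, 0 °C → rt
Reagents that add atoms: none
Why: E1cB elimination of pivalate from the β-acyloxy ester gives C2=C3, and only the ring-cis geometry (C1 cis to C4, E by CIP) fits the bridged ten-membered ring, so all C2/C3 diastereomers converge.

## Compound list

1 | (R)-(−)-α-phellandrene | CC1=CC[C@H](C(C)C)C=C1 | starting material
2 | trichloroacetyl chloride | ClC(Cl)(Cl)C(Cl)=O | starting material
3 | cis-fused 8,8-dichloro-2-methyl-5-(propan-2-yl)bicyclo[4.2.0]oct-2-en-7-one | O=C1[C@@H]2[C@@H](C(C)C)CC=C(C)[C@@H]2C1(Cl)Cl | intermediate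
4 | cis-fused 2-methyl-5-(propan-2-yl)bicyclo[4.2.0]oct-2-en-7-one | O=C1[C@@H]2[C@@H](C(C)C)CC=C(C)[C@@H]2C1 | intermediate
5 | Bredereck's reagent | CN(C)C(OC(C)(C)C)N(C)C | starting material
6 | 8-[(dimethylamino)methylidene] enaminone of 4 | O=C1[C@@H]2[C@@H](C(C)C)CC=C(C)[C@@H]2/C1=C\N(C)C | intermediate
7 | methyl (1R,2R,6R)-2-(2,2-dimethoxyethyl)-3-methyl-6-(propan-2-yl)cyclohex-3-ene-1-carboxylate | COC(=O)[C@@H]1[C@@H](C(C)C)CC=C(C)[C@@H]1CC(OC)OC | intermediate
8 | (1R,2R,6R)-2-(2,2-dimethoxyethyl)-3-methyl-6-(propan-2-yl)cyclohex-3-ene-1-carbaldehyde | O=C[C@@H]1[C@@H](C(C)C)CC=C(C)[C@@H]1CC(OC)OC | intermediate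
9 | methyl 2-(furan-2-yl)acetate | COC(=O)Cc1ccco1 | starting material
10 | methyl 2-(5-bromofuran-2-yl)acetate | COC(=O)Cc1ccc(Br)o1 | intermediate
11 | aldol pivalate with C8 dimethyl acetal (C2/C3 mixture) | COC(=O)C(c1ccc(Br)o1)C(OC(=O)C(C)(C)C)[C@@H]1[C@@H](C(C)C)CC=C(C)[C@@H]1CC(OC)OC | intermediate
12 | aldol pivalate with C8 aldehyde (C2/C3 mixture) | COC(=O)C(c1ccc(Br)o1)C(OC(=O)C(C)(C)C)[C@@H]1[C@@H](C(C)C)CC=C(C)[C@@H]1CC=O | intermediate
13 | furanophane C8 alcohol (C8 and C2/C3 mixture) | COC(=O)C1C(OC(=O)C(C)(C)C)[C@@H]2[C@@H](C(C)C)CC=C(C)[C@@H]2CC(O)c2ccc1o2 | intermediate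
14 | furanophane C8 ketone | COC(=O)C1C(OC(=O)C(C)(C)C)[C@@H]2[C@@H](C(C)C)CC=C(C)[C@@H]2CC(=O)c2ccc1o2 | intermediate
15 | (8S)-furanophane alcohol | COC(=O)C1C(OC(=O)C(C)(C)C)[C@@H]2[C@@H](C(C)C)CC=C(C)[C@@H]2C[C@H](O)c2ccc1o2 | intermediate
16 | bridged pyranone hemiketal (4,8-oxide, C7 ketone) | COC(=O)C1C(OC(=O)C(C)(C)C)[C@@H]2[C@@H](C(C)C)CC=C(C)[C@@H]2C[C@@H]2O[C@@]1(O)C=CC2=O | intermediate
17 | (7S,8S)-pyranose with C7 methyl carbinol | COC(=O)C1C(OC(=O)C(C)(C)C)[C@@H]2[C@@H](C(C)C)CC=C(C)[C@@H]2C[C@@H]2O[C@@]1(O)C=C[C@]2(C)O | intermediate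
18 | 1-methyl-1H-imidazole-4-carbaldehyde | Cn1cnc(C=O)c1 | starting material
19 | malonic acid | OC(=O)CC(=O)O | starting material
20 | (E)-3-(1-methyl-1H-imidazol-4-yl)prop-2-enoic acid | Cn1cnc(/C=C/C(=O)O)c1 | intermediate
21 | 2,3-dihydro-2-pivaloyloxy-sarcodictyin A (furanose, C8 urocanate) | COC(=O)C1C(OC(=O)C(C)(C)C)[C@@H]2[C@@H](C(C)C)CC=C(C)[C@@H]2C[C@H](OC(=O)/C=C/c2cn(C)cn2)[C@]2(C)C=C[C@@]1(O)O2 | intermediate
22 | sarcodictyin A | COC(=O)/C1=C/[C@@H]2[C@@H](C(C)C)CC=C(C)[C@@H]2C[C@H](OC(=O)/C=C/c2cn(C)cn2)[C@]2(C)C=C[C@@]1(O)O2 | target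

## Totals and risks

Total step count: 16.
Longest linear sequence: 14 (Steps 1–5, 7–13, 15, 16 from α-phellandrene).

Three steps most likely to fail:

1. **Step 9, NHK macrocyclisation.** The ring is a strained ten-membered furanophane and the substrate is a diastereomer mixture. Fallback: drop the furanophane and close the ring by acetylide addition instead. Build C4–C7 as a C7-methyl propargylic alcohol on the C8 side, form C2=C3 by Knoevenagel condensation at the C1 aldehyde, cyclise by intramolecular lithium acetylide addition to a C4 aldehyde, oxidise to the ynone, and Lindlar-reduce so that the C7-OH closes the hemiketal.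

2. **Steps 10–11, C8 control inside the macrocycle.** An sp2 C8 adds strain to the furanophane, and the ring may override catalyst control in the CBS reduction. Fallback: set C8 before ring closure. C-acylate cyclobutanone 4 with a 5-bromo-2-furoyl donor, open the 2-acylcyclobutanone by retro-Claisen (NaOMe/MeOH) to the acyclic 2-furyl ketone, and reduce it by Noyori transfer hydrogenation. Then homologate C2 and close the ring at C3–C4 by NHK onto a C3 aldehyde, adding the C15 ester late via a C3 enol triflate and Pd/CO/MeOH.

3. **Steps 15–16, the endgame.** Pyranose-to-furanose isomerisation with selective C8 acylation, then E1cB beside a free hemiketal, could suffer premature elimination, oxa-Michael addition of the free C8-OH, or acyl migration. Fallback: change the protecting-group strategy. Trap the furanose as its C8 acetate, lock C4 as the methyl ketal (MeOH, PPTS), do the elimination and the acetate-to-urocanate exchange on the locked ketal, and release the hemiketal last with CSA/H2O.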